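**Retrosynthetic overview**

1. Watsonianone A ⇒ acyclic tetraketo diester MeO2C–CMe2–CO–CMe2–CO–CH2–CH(i-Bu)–CH2–CO–CMe2–CO–CMe2–CO2Me. Each cyclohexane ring is opened at C1–C2, the bond between the ring carbon that carries the central methine (C2) and the neighbouring carbonyl carbon next to a CMe2 group (C1); in the forward sense this is a double Dieckmann condensation.
2. Tetraketo diester ⇒ 3-isobutylglutaryl dichloride + two molecules of the enolate MeO2C–CMe2–C(OLi)=CMe2 (two C-acylations). The enolate ⇒ 2,2,4,4-tetramethylcyclobutane-1,3-dione (dimethylketene dimer) + methoxide (strain-releasing ring opening). Ring opening, acylation and ring closure are run in one flask.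
3. Enabling feature: in each ring the segment C4(Me2)–C5(=O)–C6(Me2)–C1(=O) is the intact carbon ring of the ketene dimer, while C3–C2 of ring A, the methine carbon and C2–C3 of ring B are the five-carbon chain of 3-isobutylglutaric acid. The quaternary C4 and C6 leave C2 as the only enolisable carbon, so each ring is the formal insertion of a glutaryl CH2–C(=O) unit into a ring C–C bond of the strained dione.
4. Order of rings: the cyclobutanedione ring is made first (from two molecules of isobutyryl chloride) and then opened; rings A and B of the target are closed last, both in the same operation.

Key step: step 3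

Remark: the target is drawn as one of its degenerate enol tautomers, and the central methine carries two constitutionally identical rings, so the molecule has no stereocentre and no stereocontrol is needed.

**Route**

Step 1
Reactants: 1 isobutyryl chloride (2.0 equiv)
Product: 3 2,2,4,4-tetramethylcyclobutane-1,3-dione, via dimethylketene 2 (not isolated)
Conditions: Et3N (2.2 equiv), Et2O, reflux, N2; filtration, recrystallisation
Reagents that add atoms: none
Why: Dehydrochlorination of each of the two molecules of acid chloride by the tertiary amine should give dimethylketene, which has no α-hydrogen, and two molecules of it should combine in the thermal head-to-tail [2+2] ketene dimerisation to the symmetrical 1,3-dione; no stereocentre is formed.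

Step 2
Reactants: 4 3-isobutylglutaric acid [3-(2-methylpropyl)pentanedioic acid]
Product: 5 3-isobutylglutaryl dichloride [3-(2-methylpropyl)pentanedioyl dichloride]
Conditions: SOCl2 (3 equiv), DMF (cat.), 70 °C; vacuum distillation
Reagents that add atoms: thionyl chloride, O=S(Cl)Cl
Why: Acid chloride formation with thionyl chloride under DMF (Vilsmeier) catalysis, as used for glutaryl dichloride itself, should convert both carboxyl groups, the excess reagent and heat carrying the mono-chloride on before it rests as the cyclic anhydride; no stereocentre is involved.

Step 3
Reactants: 3 2,2,4,4-tetramethylcyclobutane-1,3-dione (2.2 equiv); 5 3-isobutylglutaryl dichloride (1.0 equiv)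
Product: 9 Watsonianone A, via lithium enolate 6 (not isolated), via tetraketo diester 7 (not isolated), via dilithium bis(enolate) 8 (not isolated)
Conditions: MeOH, n-BuLi (2.1 equiv each), THF, 0 °C, then 3 added slowly, −78 to 0 °C; cannulation into 5, THF, −78 °C; LiN(SiMe3)2 (4.2 equiv), −78 to 45 °C; 1 M HCl
Reagents that add atoms: none
Why: Proposed new method: methoxide adds to one carbonyl group of 3 and the adduct fragments in a retro-Claisen sense, the release of four-membered-ring strain making the opening irreversible and delivering regiospecifically the tetrasubstituted lithium enolate 6; its carbon terminus is acylated by both acyl chloride groups of 5 (to 7), and LiN(SiMe3)2 then deprotonates the two glutaryl CH2 groups, the only acidic C–H bonds in 7, so that each enolate carbon attacks the methyl ester five atoms away and expels methoxide in a Dieckmann condensation (to 8). The closest known reaction types are the alkoxide-catalysed alcoholysis of 3 to 2,2,4-trimethyl-3-oxopentanoate esters, the C-acylation of the preformed lithium enolate of such an ester with an acid chloride and the Dieckmann closure of the resulting 3,5-dioxo ester to the syncarpic acid ring; new is that the enolate is generated by the strain-releasing ring opening instead of by deprotonation, is trapped in the same flask, and that acylation and ring closure run twice on one bis-electrophile. Each six-membered ring closes in the 6-(enolendo)-exo-trig mode by forming the bond between the former glutaryl α-carbon (ring C2, the carbon that carries the methine) and the former ester carbon (ring C1, next to a CMe2 group), and the overall result is the formal insertion of a CH2–C(=O) unit into a C–C bond of each molecule of 3. No stereocentre is formed, because the central methine carries two identical rings. The step needs carbon over oxygen selectivity twice: in the acylation it is secured by the lithium counter-ion in THF without polar additives at −78 °C and by inverse addition, which also keeps proton transfer to 6 low, and in the ring closure by thermodynamic control, since any enol lactone from O-attack is reopened by the methoxide set free whereas C-attack ends irreversibly in the stabilised β-triketone enolate. The two quaternary CMe2 carbons of each arm rule out any other enolate and speed the closure (Thorpe–Ingold effect).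

**Compound list**

1 | isobutyryl chloride (2-methylpropanoyl chloride) | CC(C)C(=O)Cl | starting material
2 | dimethylketene (2-methylprop-1-en-1-one) | CC(C)=C=O | intermediate
3 | 2,2,4,4-tetramethylcyclobutane-1,3-dione | CC1(C)C(=O)C(C)(C)C1=O | intermediate
4 | 3-isobutylglutaric acid [3-(2-methylpropyl)pentanedioic acid] | CC(C)CC(CC(=O)O)CC(=O)O | starting material
5 | 3-isobutylglutaryl dichloride [3-(2-methylpropyl)pentanedioyl dichloride] | CC(C)CC(CC(=O)Cl)CC(=O)Cl | intermediate
6 | lithium enolate of methyl 2,2,4-trimethyl-3-oxopentanoate (methyl 2,2,4-trimethyl-3-oxidopent-3-enoate, lithium salt) | COC(=O)C(C)(C)C([O-])=C(C)C.[Li+] | intermediate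
7 | dimethyl 2,2,4,4,10,10,12,12-octamethyl-7-(2-methylpropyl)-3,5,9,11-tetraoxotridecanedioate | COC(=O)C(C)(C)C(=O)C(C)(C)C(=O)CC(CC(C)C)CC(=O)C(C)(C)C(=O)C(C)(C)C(=O)OC | intermediate
8 | dilithium bis(enolate) of Watsonianone A | CC(C)CC(C1=C([O-])C(C)(C)C(=O)C(C)(C)C1=O)C1=C([O-])C(C)(C)C(=O)C(C)(C)C1=O.[Li+].[Li+] | intermediate
9 | Watsonianone A, 2,2'-(3-methylbutane-1,1-diyl)bis(3-hydroxy-4,4,6,6-tetramethylcyclohex-2-ene-1,5-dione) | CC(C)CC(C1=C(O)C(C)(C)C(=O)C(C)(C)C1=O)C1=C(O)C(C)(C)C(=O)C(C)(C)C1=O | target

**Step count and risks**

Total step count: 3. Longest linear sequence: 2 steps (step 1 or step 2, then step 3).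

Steps most likely to fail:

1. Step 3 (Proposed new method). Several processes may divert the sequence:
   - oligomerisation of the dione, through attack of the new enolate on unopened dione instead of attack by methoxide;
   - acylation of the hindered enolate on oxygen instead of carbon;
   - after the first acylation, proton transfer followed by enol lactone closure onto the second acyl chloride;
   - retro-Claisen cleavage of a non-enolisable 1,3-diketone by methoxide before the ring has closed.

   Fallback (known chemistry, sets out from 3, returns at 9): methanolysis of 3 with catalytic NaOMe in MeOH should give methyl 2,2,4-trimethyl-3-oxopentanoate F1. Deprotonation with LiN(i-Pr)2 in THF at −78 °C and C-acylation with acetyl chloride should give methyl 2,2,4,4-tetramethyl-3,5-dioxohexanoate F2. Dieckmann condensation (LiN(i-Pr)2, THF, −78 °C to room temperature) closes the same C–C(=O) ring bond and should give syncarpic acid F3. Two equivalents of F3 with 3-methylbutanal and catalytic piperidine in CH2Cl2 should then give 9, where the route is rejoined, by Knoevenagel condensation to 2,2,4,4-tetramethyl-6-(3-methylbutylidene)cyclohexane-1,3,5-trione F4 (not isolated) and Michael addition of the second F3.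

2. Step 2. Ring closure of the mono-acid chloride onto the second carboxyl group may stop the conversion at the cyclic anhydride, and the dichloride may lose HCl on distillation. Fallback (sets out from 4, returns at 7): 1,1'-carbonyldiimidazole (2.2 equiv) in THF should give the bis(imidazolide) 1,5-di(1H-imidazol-1-yl)-3-(2-methylpropyl)pentane-1,5-dione F5; any anhydride is reopened by the liberated imidazole and activated again. F5 replaces 5 in step 3 (C-acylation of lithium enolates by acyl imidazoles), and the route is rejoined at 7.

3. Step 1. Amine-induced oligomerisation of the ketene to polyester, or its autoxidation, may outrun the [2+2] dimerisation. Fallback (sets out from 1, returns at 2 and thus 3): α-bromination of 1 (N-bromosuccinimide, catalytic HBr, 85 °C) should give 2-bromo-2-methylpropanoyl chloride F6. Zinc dust in ethyl acetate removes both halogens by reductive 1,2-elimination and should give amine-free dimethylketene 2, which is distilled and dimerises neat on gentle warming under N2 to 3.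

**Further compounds**

F1 | step 3 | methyl 2,2,4-trimethyl-3-oxopentanoate | COC(=O)C(C)(C)C(=O)C(C)C
F2 | step 3 | methyl 2,2,4,4-tetramethyl-3,5-dioxohexanoate | COC(=O)C(C)(C)C(=O)C(C)(C)C(C)=O
F3 | step 3 | syncarpic acid (2,2,4,4-tetramethylcyclohexane-1,3,5-trione) | CC1(C)C(=O)CC(=O)C(C)(C)C1=O
F4 | step 3 | 2,2,4,4-tetramethyl-6-(3-methylbutylidene)cyclohexane-1,3,5-trione | CC(C)CC=C1C(=O)C(C)(C)C(=O)C(C)(C)C1=O
F5 | step 2 | 1,5-di(1H-imidazol-1-yl)-3-(2-methylpropyl)pentane-1,5-dione | CC(C)CC(CC(=O)n1ccnc1)CC(=O)n1ccnc1
F6 | step 1 | 2-bromo-2-methylpropanoyl chloride | CC(C)(Br)C(Cl)=O
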